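Retrosynthetic cuts, in order: the two acetates; the bond between the substituted butenediol carbon and its chain CH2 (B-alkyl Suzuki); the diene and alkyne carbons of the chain (vinylation, carboalumination, acetylide alkylation); the ring C2–CH3 bond (enol triflate/MeMgBr); then, together, ring bonds C2–C3 and C4–C5, which excises C3–C4 as ethylene; last, the bond from ring C1 to the side chain (hydrazone alkylation).
Enabling feature: in the cyclohexene ring (C1 stereocentre, C2 methyl-bearing sp2 carbon, C3 =CH, C4 H2, C5 H2, C6 Me2) the unit C3–C4 is unsubstituted and lies between C2, which can be a carbonyl, and C5; the remaining atoms C2–C1–C6–C5 are therefore a 2-alkyl-3,3-dimethylcyclobutanone, whose ring strain drives insertion of ethylene into its C2–C5 bond.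
Forward order: symmetric 3,3-dimethylcyclobutanone → RAMP-hydrazone alkylation → strain-release two-carbon ring expansion to the six-membered ring → kinetic enol triflate and methylation (alkene fixed at C2=C3) → linear chain growth (alkyne, carboalumination/vinylation, hydroboration/Suzuki with (Z)-2-iodobut-2-ene-1,4-diol) → acetylation.
Stereochemistry: C1 is set by the RAMP auxiliary and is never deprotonated afterwards; the chain E alkene comes from syn carboalumination and the butenediol geometry from trans hydroalumination/iodination, both carried through couplings that retain geometry.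
Key step: step 4

Assumption: the RAMP azaenolate of the cyclobutanone is taken to follow the usual sense of SAMP/RAMP alkylation (RAMP gives the (S) α-carbon here); if the four-membered ring reverses it, SAMP is used in the same way.

Step 1
Reactants: 1 3,3-dimethylcyclobutan-1-one; 2 (R)-1-amino-2-(methoxymethyl)pyrrolidine (RAMP)
Product: 3 (R)-N-(3,3-dimethylcyclobutylidene)-2-(methoxymethyl)pyrrolidin-1-amine
Conditions: neat, 60 °C; then 4 Å MS, Et2O
Reagents that add atoms: none
Why: Condensation of the unhindered, strained ketone with the N-amino auxiliary (Enders hydrazone formation) should be straightforward, and because 1 is symmetric both α-carbons are equivalent, so no regiochemical question arises.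

Step 2
Reactants: 3 (R)-N-(3,3-dimethylcyclobutylidene)-2-(methoxymethyl)pyrrolidin-1-amine; 4 tert-butyl(2-iodoethoxy)dimethylsilane
Product: 6 (2R)-N-[(2S)-2-{2-[(tert-butyldimethylsilyl)oxy]ethyl}-3,3-dimethylcyclobutylidene]-2-(methoxymethyl)pyrrolidin-1-amine (C=N geometry not fixed), via lithium azaenolate 5 (not isolated)
Conditions: LiN(iPr)2, THF, 0 °C; then 4, −100 °C → rt
Reagents that add atoms: none
Why: In the Enders RAMP-hydrazone alkylation the lithium azaenolate, held in the ring-enforced E(C=C)/Z(C–N) geometry with lithium chelated by the methoxy group, should be alkylated by the primary iodide on the face turned away from the pyrrolidine, which sets the (S) α-carbon.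

Step 3
Reactants: 6 (2R)-N-[(2S)-2-{2-[(tert-butyldimethylsilyl)oxy]ethyl}-3,3-dimethylcyclobutylidene]-2-(methoxymethyl)pyrrolidin-1-amine
Product: 7 (S)-2-{2-[(tert-butyldimethylsilyl)oxy]ethyl}-3,3-dimethylcyclobutan-1-one
Conditions: O3, CH2Cl2, −78 °C; then Ar purge
Reagents that add atoms: ozone, [O-][O+]=O
Why: Oxidative hydrazone cleavage by ozone at −78 °C is neutral, so the ketone should be released without enolisation of the α-stereocentre, the silyl ether is inert and no C=C bond is present yet.

Step 4
Reactants: 7 (S)-2-{2-[(tert-butyldimethylsilyl)oxy]ethyl}-3,3-dimethylcyclobutan-1-one; 8 ethylene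
Product: 9 (S)-2-{2-[(tert-butyldimethylsilyl)oxy]ethyl}-3,3-dimethylcyclohexan-1-one
Conditions: Ni(cod)2 (10 mol%), PCy3 (20 mol%), ethylene (10 bar), toluene, 90 °C
Reagents that add atoms: none
Why: Proposed new method: zerovalent nickel should join the strained C=O of 7 and coordinated ethylene by oxidative cyclisation to a spiro oxanickelacyclopentane, β-carbon elimination then opens the four-membered ring (about 26 kcal/mol of strain released) to a seven-membered nickelacycle, and C(sp3)–C(sp3) reductive elimination delivers the ketone, so the carbonyl carbon–CH2 bond and the CH2–CH2 bond are made in one operation. The closest known reaction types are the Ni(cod)2/PCy3-catalysed intermolecular insertion of alkynes into cyclobutanones to give cyclohexenones and its intramolecular alkene variant; intermolecular insertion of ethylene itself is the extension proposed. The six-membered ring arises by two-carbon ring expansion of the four-membered ring (formal 4+2 of its acyl–alkyl unit with the π bond), closed by reductive elimination, not by cyclisation of an open chain. No stereocentre is created; the existing α-stereocentre is a spectator whose C–H bond is never broken in a medium that is neither acidic nor basic, so its configuration should be retained as it is for α-substituted azetidinones in the known alkyne insertions. The step needs cleavage of the carbonyl–CH2 bond in preference to the carbonyl–CH(R) bond, which the α-substituent secures because β-carbon elimination hands the less hindered primary carbon to nickel, and it needs reductive elimination to outrun β-hydride loss from the Ni–CH2CH2C(=O) arm, which the bulky donor phosphine and the ethylene pressure should favour.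

Step 5
Reactants: 9 (S)-2-{2-[(tert-butyldimethylsilyl)oxy]ethyl}-3,3-dimethylcyclohexan-1-one
Product: 11 (S)-6-{2-[(tert-butyldimethylsilyl)oxy]ethyl}-5,5-dimethylcyclohex-1-en-1-yl trifluoromethanesulfonate, via lithium enolate 10 (not isolated)
Conditions: LiN(iPr)2, THF, −78 °C (ketone added to base); then PhNTf2, −78 → 0 °C
Reagents that add atoms: N-phenylbis(trifluoromethanesulfonimide), O=S(=O)(N(c1ccccc1)S(=O)(=O)C(F)(F)F)C(F)(F)F
Why: Kinetic deprotonation should take the unhindered CH2 proton and not the tertiary C–H flanked by the quaternary carbon, and O-triflation of that enolate (kinetic enol triflate formation) fixes the double bond away from the stereocentre, which therefore stays intact.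

Step 6
Reactants: 11 (S)-6-{2-[(tert-butyldimethylsilyl)oxy]ethyl}-5,5-dimethylcyclohex-1-en-1-yl trifluoromethanesulfonate
Product: 12 (S)-tert-butyldimethyl[2-(2,6,6-trimethylcyclohex-2-en-1-yl)ethoxy]silane
Conditions: MeMgBr, Fe(acac)3 (5 mol%), THF/NMP, −30 → 0 °C
Reagents that add atoms: methylmagnesium bromide, C[Mg]Br
Why: Iron-catalysed cross-coupling of an alkenyl triflate with a Grignard reagent (Kochi–Fürstner coupling) replaces OTf by CH3 at the same carbon, so the ring alkene is placed at C2=C3 with no opportunity to drift to the tetrasubstituted isomer.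

Step 7
Reactants: 12 (S)-tert-butyldimethyl[2-(2,6,6-trimethylcyclohex-2-en-1-yl)ethoxy]silane
Product: 13 (S)-2-(2,6,6-trimethylcyclohex-2-en-1-yl)ethan-1-ol
Conditions: Bu4NF, THF, rt
Reagents that add atoms: none
Why: Fluoride cleaves the Si–O bond (silyl ether deprotection) and nothing else in 12 is sensitive to fluoride or mild base.

Step 8
Reactants: 13 (S)-2-(2,6,6-trimethylcyclohex-2-en-1-yl)ethan-1-ol
Product: 14 (S)-6-(2-iodoethyl)-1,5,5-trimethylcyclohex-1-ene
Conditions: I2, PPh3, imidazole, CH2Cl2, 0 °C → rt
Reagents that add atoms: iodine, II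
Why: Appel-type iodination (Garegg–Samuelsson conditions) converts the primary alcohol to the iodide by SN2 in a buffered medium that should leave the acid-sensitive ring alkene where it is.

Step 9
Reactants: 14 (S)-6-(2-iodoethyl)-1,5,5-trimethylcyclohex-1-ene
Product: 15 (S)-6-(but-3-yn-1-yl)-1,5,5-trimethylcyclohex-1-ene
Conditions: LiC≡CH·H2NCH2CH2NH2, DMSO, 10 °C → rt
Reagents that add atoms: lithium acetylide–ethylenediamine complex, [Li]C#C.NCCN
Why: SN2 displacement of the unhindered primary iodide by lithium acetylide in DMSO (acetylide alkylation) should add the two alkyne carbons without touching the remote stereocentre or the ring alkene.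

Step 10
Reactants: 15 (S)-6-(but-3-yn-1-yl)-1,5,5-trimethylcyclohex-1-ene
Product: 17 (S)-1,5,5-trimethyl-6-[(3E)-3-methylhexa-3,5-dien-1-yl]cyclohex-1-ene, via alkenyldimethylalane 16 (not isolated)
Conditions: AlMe3, Cp2ZrCl2 (25 mol%), CH2Cl2, 0 °C → rt; then vinyl bromide, Pd(PPh3)4 (5 mol%), ZnCl2 (20 mol%), THF, rt
Reagents that add atoms: trimethylaluminium, C[Al](C)C; vinyl bromide, C=CBr
Why: Zirconium-catalysed carboalumination (Negishi) adds CH3 and Al syn across the terminal alkyne with Al on the end carbon, and the palladium-catalysed alkenyl–alkenyl coupling with vinyl bromide proceeds with retention, so the trisubstituted alkene should form as the E isomer while the ring alkene is inert.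

Step 11
Reactants: 18 but-2-yne-1,4-diol
Product: 20 (Z)-2-iodobut-2-ene-1,4-diol, via cyclic alkenylaluminate 19 (not isolated)
Conditions: NaAlH2(OCH2CH2OCH3)2, THF, 0 °C → rt; then I2, −78 °C → rt
Reagents that add atoms: iodine, II
Why: The aluminium alkoxide formed from the diol delivers hydride intramolecularly in a trans hydroalumination and iodinolysis of the C–Al bond occurs with retention, which places the two CH2OH groups trans and iodine cis to the distal CH2OH.

Step 12
Reactants: 17 (S)-1,5,5-trimethyl-6-[(3E)-3-methylhexa-3,5-dien-1-yl]cyclohex-1-ene; 20 (Z)-2-iodobut-2-ene-1,4-diol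
Product: 22 (2E)-2-{(3E)-4-methyl-6-[(1S)-2,6,6-trimethylcyclohex-2-en-1-yl]hex-3-en-1-yl}but-2-ene-1,4-diol, via homoallylic 9-BBN borane 21 (not isolated)
Conditions: 9-BBN, THF, 0 °C → rt; then 20, PdCl2(dppf) (5 mol%), AsPh3, 3 M aq. NaOH, THF/DMF, rt
Reagents that add atoms: none
Why: 9-BBN should add only to the terminal CH=CH2 of the diene with boron on the end carbon (anti-Markovnikov hydroboration), and the B-alkyl Suzuki–Miyaura coupling with the iodoalkene runs with retention of its geometry, which gives the two-CH2 spacer and the E-butenediol unit of the target.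

Step 13
Reactants: 22 (2E)-2-{(3E)-4-methyl-6-[(1S)-2,6,6-trimethylcyclohex-2-en-1-yl]hex-3-en-1-yl}but-2-ene-1,4-diol
Product: 23 (2E)-2-{(3E)-4-methyl-6-[(1S)-2,6,6-trimethylcyclohex-2-en-1-yl]hex-3-en-1-yl}but-2-ene-1,4-diyl diacetate (CNP0186001.1)
Conditions: Ac2O, pyridine, DMAP (cat.), CH2Cl2, 0 °C → rt
Reagents that add atoms: acetic anhydride, CC(=O)OC(C)=O
Why: DMAP-catalysed acetylation of the two primary allylic alcohols is a standard esterification that should not touch the alkenes or the stereocentre.

Compound list
1 | 3,3-dimethylcyclobutan-1-one | CC1(C)CC(=O)C1 | starting material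
2 | (R)-1-amino-2-(methoxymethyl)pyrrolidine (RAMP) | COC[C@H]1CCCN1N | starting material
3 | (R)-N-(3,3-dimethylcyclobutylidene)-2-(methoxymethyl)pyrrolidin-1-amine | CC1(C)CC(=NN2CCC[C@@H]2COC)C1 | intermediate
4 | tert-butyl(2-iodoethoxy)dimethylsilane | CC(C)(C)[Si](C)(C)OCCI | starting material
5 | lithium azaenolate of 3 | [Li+].COC[C@H]1CCCN1[N-]C1=CC(C)(C)C1 | intermediate
6 | (2R)-N-[(2S)-2-{2-[(tert-butyldimethylsilyl)oxy]ethyl}-3,3-dimethylcyclobutylidene]-2-(methoxymethyl)pyrrolidin-1-amine | CC(C)(C)[Si](C)(C)OCC[C@@H]1C(=NN2CCC[C@@H]2COC)CC1(C)C | intermediate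
7 | (S)-2-{2-[(tert-butyldimethylsilyl)oxy]ethyl}-3,3-dimethylcyclobutan-1-one | CC(C)(C)[Si](C)(C)OCC[C@@H]1C(=O)CC1(C)C | intermediate
8 | ethylene | C=C | starting material
9 | (S)-2-{2-[(tert-butyldimethylsilyl)oxy]ethyl}-3,3-dimethylcyclohexan-1-one | CC(C)(C)[Si](C)(C)OCC[C@@H]1C(=O)CCCC1(C)C | intermediate
10 | lithium (S)-6-{2-[(tert-butyldimethylsilyl)oxy]ethyl}-5,5-dimethylcyclohex-1-en-1-olate | [Li+].CC(C)(C)[Si](C)(C)OCC[C@@H]1C([O-])=CCCC1(C)C | intermediate
11 | (S)-6-{2-[(tert-butyldimethylsilyl)oxy]ethyl}-5,5-dimethylcyclohex-1-en-1-yl trifluoromethanesulfonate | CC(C)(C)[Si](C)(C)OCC[C@@H]1C(OS(=O)(=O)C(F)(F)F)=CCCC1(C)C | intermediate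
12 | (S)-tert-butyldimethyl[2-(2,6,6-trimethylcyclohex-2-en-1-yl)ethoxy]silane | CC(C)(C)[Si](C)(C)OCC[C@@H]1C(C)=CCCC1(C)C | intermediate
13 | (S)-2-(2,6,6-trimethylcyclohex-2-en-1-yl)ethan-1-ol | OCC[C@@H]1C(C)=CCCC1(C)C | intermediate
14 | (S)-6-(2-iodoethyl)-1,5,5-trimethylcyclohex-1-ene | ICC[C@@H]1C(C)=CCCC1(C)C | intermediate
15 | (S)-6-(but-3-yn-1-yl)-1,5,5-trimethylcyclohex-1-ene | C#CCC[C@@H]1C(C)=CCCC1(C)C | intermediate
16 | dimethyl{(1E)-2-methyl-4-[(1S)-2,6,6-trimethylcyclohex-2-en-1-yl]but-1-en-1-yl}alumane | C[Al](C)/C=C(\C)CC[C@@H]1C(C)=CCCC1(C)C | intermediate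
17 | (S)-1,5,5-trimethyl-6-[(3E)-3-methylhexa-3,5-dien-1-yl]cyclohex-1-ene | C=C/C=C(\C)CC[C@@H]1C(C)=CCCC1(C)C | intermediate
18 | but-2-yne-1,4-diol | OCC#CCO | starting material
19 | disodium alkenylaluminate from 18 (2,5-dihydro-1,2-oxaluminole, drawn as a monomer) | [Na+].[Na+].COCCO[Al-]1(OCCOC)OCC=C1CO[AlH-](OCCOC)OCCOC | intermediate
20 | (Z)-2-iodobut-2-ene-1,4-diol | OC/C=C(\I)CO | intermediate
21 | 9-{(3E)-4-methyl-6-[(1S)-2,6,6-trimethylcyclohex-2-en-1-yl]hex-3-en-1-yl}-9-borabicyclo[3.3.1]nonane | C1CC2CCCC(C1)B2CC/C=C(\C)CC[C@@H]1C(C)=CCCC1(C)C | intermediate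
22 | (2E)-2-{(3E)-4-methyl-6-[(1S)-2,6,6-trimethylcyclohex-2-en-1-yl]hex-3-en-1-yl}but-2-ene-1,4-diol | OC/C=C(\CC/C=C(\C)CC[C@@H]1C(C)=CCCC1(C)C)CO | intermediate
23 | (2E)-2-{(3E)-4-methyl-6-[(1S)-2,6,6-trimethylcyclohex-2-en-1-yl]hex-3-en-1-yl}but-2-ene-1,4-diyl diacetate (CNP0186001.1) | CC(=O)OC/C=C(\CC/C=C(\C)CC[C@@H]1C(C)=CCCC1(C)C)COC(C)=O | target

Total step count: 13. Longest linear sequence: 12 steps (steps 1–10, 12 and 13); step 11 makes the coupling partner.

Steps most likely to fail

Step 4 (ethylene insertion). The nickelacycle may lose a β-hydride from its Ni–CH2CH2–C(=O) arm and open to a vinyl ketone faster than it closes by C(sp3)–C(sp3) reductive elimination, or ethylene may fail to enter oxidative cyclisation with the ketone at all. The fallback sets out from 7 and comes back at 9 by two known one-carbon ring enlargements instead of one two-carbon insertion. Diazomethane (Et2O/MeOH, 0 °C) homologates cyclobutanones without a catalyst and should migrate the less substituted CH2, giving (S)-2-{2-[(tert-butyldimethylsilyl)oxy]ethyl}-3,3-dimethylcyclopentan-1-one F1. A second insertion with diazomethane and catalytic BF3·OEt2 (Et2O, −20 °C), again on the CH2 side, should give 9.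

Step 2 (hydrazone alkylation). SN2 at the azaenolate carbon next to the quaternary centre may be slow enough for E2 elimination of the β-silyloxy iodide and loss of facial control to compete. The fallback sets out from 3 and comes back at 6, using an activated electrophile and adjusting the oxidation level afterwards. The azaenolate 5 is alkylated with tert-butyl bromoacetate (THF, −78 °C) to give tert-butyl 2-[(1S)-2-{[(2R)-2-(methoxymethyl)pyrrolidin-1-yl]imino}-4,4-dimethylcyclobutyl]acetate F2. LiAlH4 (THF, 0 °C), to which the dialkylhydrazone is inert, should reduce the ester to 2-[(1S)-2-{[(2R)-2-(methoxymethyl)pyrrolidin-1-yl]imino}-4,4-dimethylcyclobutyl]ethan-1-ol F3. Silylation with TBSCl and imidazole (DMF, rt) then gives 6.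

Step 12 (hydroboration/Suzuki coupling). Transmetalation of the homoallylic borane to palladium may be slowed by the free 1,4-diol (borate and palladium alkoxide formation), so that protodeboronation or ionisation of the allylic C–O bonds takes over. The fallback sets out from 17 through borane 21 and comes back at 22, replacing the cross-coupling by a chelation-controlled anti carbomagnesiation of the alkyne 18. Oxidation of 21 with NaOH/H2O2 gives (3E)-4-methyl-6-[(1S)-2,6,6-trimethylcyclohex-2-en-1-yl]hex-3-en-1-ol F4. CBr4/PPh3 (CH2Cl2, 0 °C) converts it to (S)-6-[(3E)-6-bromo-3-methylhex-3-en-1-yl]-1,5,5-trimethylcyclohex-1-ene F5, and magnesium in THF gives bromo{(3E)-4-methyl-6-[(1S)-2,6,6-trimethylcyclohex-2-en-1-yl]hex-3-en-1-yl}magnesium F6. Used in excess with CuI (10 mol%) in refluxing THF, F6 should add to 18 trans across the triple bond through the five-membered magnesium alkoxide chelate, and aqueous work-up gives 22 with the same E-butenediol geometry.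

Further compounds
F1 | step 4 | (S)-2-{2-[(tert-butyldimethylsilyl)oxy]ethyl}-3,3-dimethylcyclopentan-1-one | CC(C)(C)[Si](C)(C)OCC[C@@H]1C(=O)CCC1(C)C
F2 | step 2 | tert-butyl 2-[(1S)-2-{[(2R)-2-(methoxymethyl)pyrrolidin-1-yl]imino}-4,4-dimethylcyclobutyl]acetate | CC(C)(C)OC(=O)C[C@@H]1C(=NN2CCC[C@@H]2COC)CC1(C)C
F3 | step 2 | 2-[(1S)-2-{[(2R)-2-(methoxymethyl)pyrrolidin-1-yl]imino}-4,4-dimethylcyclobutyl]ethan-1-ol | OCC[C@@H]1C(=NN2CCC[C@@H]2COC)CC1(C)C
F4 | step 12 | (3E)-4-methyl-6-[(1S)-2,6,6-trimethylcyclohex-2-en-1-yl]hex-3-en-1-ol | OCC/C=C(\C)CC[C@@H]1C(C)=CCCC1(C)C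
F5 | step 12 | (S)-6-[(3E)-6-bromo-3-methylhex-3-en-1-yl]-1,5,5-trimethylcyclohex-1-ene | BrCC/C=C(\C)CC[C@@H]1C(C)=CCCC1(C)C
F6 | step 12 | bromo{(3E)-4-methyl-6-[(1S)-2,6,6-trimethylcyclohex-2-en-1-yl]hex-3-en-1-yl}magnesium | Br[Mg]CC/C=C(\C)CC[C@@H]1C(C)=CCCC1(C)C
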